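## Retrosynthetic overview
1. Target 20 ⇒ ketal hydrolysis and OH-directed epoxidation of (S)-dienol 18 ⇒ CBS reduction of dienone 17. The carbinol centre is set first and controls both oxirane carbons.
2. 17 ⇒ acetylation and Morita–Baylis–Hillman hydroxymethylation of the 3-farnesyl p-quinone monoketal 15.
3. The key disconnection lies inside the side chain, at C1′–C2′: the vinylogous α-keto radical from bromide 13 couples with the (E,E)-C14 alkenylalane 14 on nickel. C1′ is the methyl carbon of m-cresol.
4. 13 ⇐ m-cresol (oxidative dearomatisation, then Wohl–Ziegler bromination). 14 ⇐ two Zr-catalysed methylaluminations and one decarboxylative radical alkenylation, from C6, C5 and C2 pieces.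
5. Rings: the carbocycle is inherited from m-cresol and is never built. The oxirane is the only ring formed, in the last step.

Assumption: the SMILES is read as the (1R,2R,6R) isomer, with the epoxide oxygen and the secondary OH cis. "Farnesyl" means (2E,6E)-3,7,11-trimethyldodeca-2,6,10-trien-1-yl, numbered C1′ onward from the ring.

## Route

Step 1
Reactants: 1 5-bromo-2-methylpent-2-ene
Product: 2 6-methylhept-5-en-1-yne
Conditions: LiC≡CH·H2NCH2CH2NH2 (1.3 equiv), DMSO, 0 °C → rt
Reagents that add atoms: lithium acetylide–ethylenediamine complex, [Li+].[C-]#C.NCCN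
Why: SN2 alkylation of acetylide on a primary bromide in DMSO outruns E2, and no stereocentre is involved.

Step 2
Reactants: 2 6-methylhept-5-en-1-yne
Product: 4 (1E)-1-iodo-2,6-dimethylhepta-1,5-diene, via alkenyl(dimethyl)alane 3 (not isolated)
Conditions: Me3Al (2 equiv), Cp2ZrCl2 (0.25 equiv), CH2Cl2, 0 °C → rt; then I2, THF, −30 → 0 °C
Reagents that add atoms: trimethylaluminium, C[Al](C)C; iodine, II
Why: Negishi Zr-catalysed methylalumination adds Me and Al syn with Al on the terminal carbon, and iodinolysis retains geometry, so the E-trisubstituted alkene is fixed (>98:2).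

Step 3
Reactants: 4 (1E)-1-iodo-2,6-dimethylhepta-1,5-diene; 5 pent-4-ynoic acid
Product: 9 (5E)-6,10-dimethylundeca-5,9-dien-1-yne, via NHPI ester 6 (not isolated), via alkenyllithium 7 (not isolated), via alkenylzinc chloride 8 (not isolated)
Conditions: (a) 5, N-hydroxyphthalimide, DIC, cat. DMAP, CH2Cl2, rt; (b) 4 (2 equiv), t-BuLi (2 equiv per 4), Et2O, −78 °C, then ZnCl2, THF, → 0 °C; (c) combine a and b, Ni(acac)2 (10 mol %), 2,2′-bipyridine (10 mol %), THF–DMF, rt
Reagents that add atoms: N-hydroxyphthalimide, O=C1c2ccccc2C(=O)N1O (into 6 only); tert-butyllithium, [Li]C(C)(C)C (Li into 7 only); zinc chloride, Cl[Zn]Cl (into 8 only)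
Why: In this Ni-catalysed decarboxylative alkenylation of a redox-active ester, electron transfer and CO2 loss give the primary but-3-ynyl radical, which alkenyl–Ni captures and couples with retention of the E geometry, leaving the terminal alkyne untouched.

Step 4
Reactants: 10 3-methylphenol (m-cresol)
Product: 12 4,4-dimethoxy-3-methylcyclohexa-2,5-dien-1-one, via 4-methoxy-3-methylphenol 11 (not isolated)
Conditions: PhI(OAc)2 (2.1 equiv), MeOH, 0 °C → rt
Reagents that add atoms: methanol, CO
Why: Two successive hypervalent-iodine oxidative dearomatisations with para attack of MeOH give the p-quinone monoketal, which differentiates the future carbinol carbon (C=O) from the future ketone carbon (ketal).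

Step 5
Reactants: 12 4,4-dimethoxy-3-methylcyclohexa-2,5-dien-1-one
Product: 13 3-(bromomethyl)-4,4-dimethoxycyclohexa-2,5-dien-1-one
Conditions: NBS (1.05 equiv), AIBN (5 mol %), solid K2CO3, PhCF3, 80 °C
Reagents that add atoms: N-bromosuccinimide, O=C1CCC(=O)N1Br
Why: In this Wohl–Ziegler bromination the γ-methyl carries the only allylic C–H bonds and gives a resonance-stabilised radical, while the carbonate removes traces of HBr that would attack the ketal.

Step 6 (key step)
Reactants: 9 (5E)-6,10-dimethylundeca-5,9-dien-1-yne; 13 3-(bromomethyl)-4,4-dimethoxycyclohexa-2,5-dien-1-one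
Product: 15 4,4-dimethoxy-3-[(2E,6E)-3,7,11-trimethyldodeca-2,6,10-trien-1-yl]cyclohexa-2,5-dien-1-one, via trienyl(dimethyl)alane 14 (not isolated)
Conditions: 9, Me3Al (1.5 equiv), Cp2ZrCl2 (0.2 equiv), ClCH2CH2Cl, rt; excess Me3Al removed in vacuo; THF, −20 °C; 13 (0.85 equiv), NiCl2·glyme (5 mol %), 4,4′-di-tert-butyl-2,2′-bipyridine (6 mol %), −20 → 0 °C; Rochelle salt work-up
Reagents that add atoms: trimethylaluminium, C[Al](C)C
Why: Proposed new method: methylalumination fixes the second E-alkene and the alane transmetalates to bipyridine-ligated nickel; the Ni(I)–alkenyl species abstracts bromine from 13 (a vinylogous α-bromoketone with a very weak C–Br bond) to give a delocalised vinylogous α-keto carbon radical, which recombines with Ni(II) at its unhindered primary terminus, and reductive elimination from Ni(III) forms C1′–C2′ with retention of alkene geometry, faster than the THF-complexed alane attacks ketone or ketal at −20 °C; the closest known reaction types are the Ni-catalysed coupling of alkenylalanes with chloromethylquinones and the radical Ni-catalysed alkenylation of α-bromoketones with alkenyl–metal reagents; no stereocentre is formed.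

Step 7
Reactants: 15 3-farnesyl quinone monoketal
Product: 16 2-(hydroxymethyl)-4,4-dimethoxy-5-farnesylcyclohexa-2,5-dien-1-one
Conditions: 37 % aq. HCHO (3 equiv), DMAP (0.3 equiv), THF–H2O 1:1, rt
Reagents that add atoms: formaldehyde, C=O
Why: In this Morita–Baylis–Hillman hydroxymethylation DMAP can add only to the β-unsubstituted enone arm (the other β-carbon carries the farnesyl chain), so CH2OH enters next to the ketone and para to the chain.

Step 8
Reactants: 16 Baylis–Hillman alcohol
Product: 17 (3,3-dimethoxy-6-oxo-4-farnesylcyclohexa-1,4-dien-1-yl)methyl acetate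
Conditions: Ac2O, pyridine, CH2Cl2, 0 °C
Reagents that add atoms: acetic anhydride, CC(=O)OC(C)=O
Why: This is a plain O-acetylation of the only hydroxyl group, run cold and without DMAP so that no SN2′ displacement of the new allylic acetate occurs.

Step 9
Reactants: 17 acetoxymethyl dienone
Product: 18 [(6S)-6-hydroxy-3,3-dimethoxy-4-farnesylcyclohexa-1,4-dien-1-yl]methyl acetate
Conditions: (R)-Me-CBS (0.2 equiv), catecholborane (1.5 equiv), toluene, −78 °C; MeOH quench, carbonate-buffer wash, filtration through Et3N-deactivated silica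
Reagents that add atoms: none
Why: In this Corey–Bakshi–Shibata 1,2-reduction the α-branched C(CH2OAc)= flank acts as the large group against the α-unsubstituted CH= flank, so the (R)-catalyst gives the (S)-carbinol (2R in the target), and catecholborane at −78 °C leaves the acetate and the isolated alkenes alone.

Step 10
Reactants: 18 (S)-dienol
Product: 20 [(1R,2R,6R)-2-hydroxy-5-oxo-6-farnesyl-7-oxabicyclo[4.1.0]hept-3-en-3-yl]methyl acetate (target), via epoxy ketal 19 (not isolated)
Conditions: VO(acac)2 (3 mol %), t-BuOOH (1.05 equiv, decane), CH2Cl2, 0 °C; then montmorillonite K10, moist CH2Cl2, rt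
Reagents that add atoms: tert-butyl hydroperoxide, CC(C)(C)OO; water, O
Why: Hydroxyl-directed vanadium epoxidation delivers oxygen syn to the OH onto the more electron-rich allylic alkene (farnesyl-substituted rather than acetoxymethyl-substituted, with the remote chain alkenes undirected), which sets both oxirane centres cis to the carbinol, and mild acid-clay hydrolysis of the allylic ketal then unmasks the enone.

## Compound list
1 | 5-bromo-2-methylpent-2-ene | CC(C)=CCCBr | starting material
2 | 6-methylhept-5-en-1-yne | C#CCCC=C(C)C | intermediate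
3 | [(1E)-2,6-dimethylhepta-1,5-dien-1-yl]dimethylalane | C[Al](C)/C=C(\C)CCC=C(C)C | intermediate
4 | (1E)-1-iodo-2,6-dimethylhepta-1,5-diene | I/C=C(\C)CCC=C(C)C | intermediate
5 | pent-4-ynoic acid | C#CCCC(=O)O | starting material
6 | 1,3-dioxoisoindolin-2-yl pent-4-ynoate | C#CCCC(=O)ON1C(=O)c2ccccc2C1=O | intermediate
7 | [(1E)-2,6-dimethylhepta-1,5-dien-1-yl]lithium | [Li]/C=C(\C)CCC=C(C)C | intermediate
8 | chloro[(1E)-2,6-dimethylhepta-1,5-dien-1-yl]zinc | Cl[Zn]/C=C(\C)CCC=C(C)C | intermediate
9 | (5E)-6,10-dimethylundeca-5,9-dien-1-yne | C#CCC/C=C(\C)CCC=C(C)C | intermediate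
10 | 3-methylphenol (m-cresol) | Cc1cccc(O)c1 | starting material
11 | 4-methoxy-3-methylphenol | COc1ccc(O)cc1C | intermediate
12 | 4,4-dimethoxy-3-methylcyclohexa-2,5-dien-1-one | CC1=CC(=O)C=CC1(OC)OC | intermediate
13 | 3-(bromomethyl)-4,4-dimethoxycyclohexa-2,5-dien-1-one | BrCC1=CC(=O)C=CC1(OC)OC | intermediate
14 | dimethyl[(1E,5E)-2,6,10-trimethylundeca-1,5,9-trien-1-yl]alane | C[Al](C)/C=C(\C)CC/C=C(\C)CCC=C(C)C | intermediate
15 | 4,4-dimethoxy-3-[(2E,6E)-farnesyl]cyclohexa-2,5-dien-1-one | COC1(OC)C=CC(=O)C=C1C/C=C(\C)CC/C=C(\C)CCC=C(C)C | intermediate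
16 | 2-(hydroxymethyl)-4,4-dimethoxy-5-[(2E,6E)-farnesyl]cyclohexa-2,5-dien-1-one | COC1(OC)C=C(CO)C(=O)C=C1C/C=C(\C)CC/C=C(\C)CCC=C(C)C | intermediate
17 | {3,3-dimethoxy-6-oxo-4-[(2E,6E)-farnesyl]cyclohexa-1,4-dien-1-yl}methyl acetate | COC1(OC)C=C(COC(C)=O)C(=O)C=C1C/C=C(\C)CC/C=C(\C)CCC=C(C)C | intermediate
18 | {(6S)-6-hydroxy-3,3-dimethoxy-4-[(2E,6E)-farnesyl]cyclohexa-1,4-dien-1-yl}methyl acetate | CC(=O)OCC1=CC(OC)(OC)C(C/C=C(\C)CC/C=C(\C)CCC=C(C)C)=C[C@@H]1O | intermediate
19 | {(1R,2R,6R)-2-hydroxy-5,5-dimethoxy-6-[(2E,6E)-farnesyl]-7-oxabicyclo[4.1.0]hept-3-en-3-yl}methyl acetate (oxirane O cis to OH) | CC(=O)OCC1=CC(OC)(OC)[C@]2(C/C=C(\C)CC/C=C(\C)CCC=C(C)C)O[C@@H]2[C@@H]1O | intermediate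
20 | {(1R,2R,6R)-2-hydroxy-5-oxo-6-[(2E,6E)-farnesyl]-7-oxabicyclo[4.1.0]hept-3-en-3-yl}methyl acetate | CC(=O)OCC1=CC(=O)[C@]2(C/C=C(\C)CC/C=C(\C)CCC=C(C)C)O[C@@H]2[C@@H]1O | target

## Step count and risks
Total steps: 10. Longest linear sequence: 8 (steps 1, 2, 3, 6, 7, 8, 9, 10).

**Step 6.** The risks are:
- nickel-catalysed conjugate addition to the free enone arm
- methyl transfer from aluminium
- reductive dimerisation of 13
- ketal ionisation by aluminium

The fallback sets out from 10 and 14 and comes back at 15. It moves the radical coupling in front of the dearomatisation. Acetylate 10 to 3-methylphenyl acetate F1, then brominate under Wohl–Ziegler conditions to 3-(bromomethyl)phenyl acetate F2. Couple the plain benzylic radical of F2 with alane 14 under the same nickel catalysis to give 3-farnesylphenyl acetate F3, and methanolyse (K2CO3, MeOH) to 3-farnesylphenol F4. Oxidise F4 with two equivalents of PhI(OAc)2 in MeOH, through 3-farnesyl-4-methoxyphenol F5, to 15. This costs three more steps, but no enone or ketal is present while nickel and aluminium are in the flask.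

**Step 7.** The β-carbon is flanked by the ketal, so the reaction may be slow, and the amine adduct may aromatise by loss of MeOH. The fallback sets out from 15 and comes back at 16. It replaces organocatalytic C–C bond formation by halogenation and cross-coupling. I2–pyridine α-iodination, which again is possible only on the β-unsubstituted arm, gives 2-iodo-4,4-dimethoxy-5-farnesylcyclohexa-2,5-dien-1-one F6. A Stille coupling of F6 with (tributylstannyl)methanol (Pd2(dba)3, AsPh3, CuI) gives 16.

**Step 9.** Both ketone flanks are vinylic, so the ee may be modest, and 18 can aromatise by loss of MeOH on handling. The fallback sets out from 17 and comes back at 19. It sets the absolute configuration in the epoxidation instead of the reduction. Luche reduction gives the racemic dienol F7. A vanadium/chiral bishydroxamic acid catalysed epoxidation with t-BuOOH is then run to about 50 % conversion as a kinetic resolution, using the ligand antipode matched to the S alcohol, and gives 19. Compound 19 is hydrolysed as in step 10. The unreacted (R)-dienol F8 is separated and reoxidised with MnO2 to 17.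

## Further compounds
F1 | step 6 | 3-methylphenyl acetate | CC(=O)Oc1cccc(C)c1
F2 | step 6 | 3-(bromomethyl)phenyl acetate | CC(=O)Oc1cccc(CBr)c1
F3 | step 6 | 3-[(2E,6E)-farnesyl]phenyl acetate | CC(=O)Oc1cccc(C/C=C(\C)CC/C=C(\C)CCC=C(C)C)c1
F4 | step 6 | 3-[(2E,6E)-farnesyl]phenol | Oc1cccc(C/C=C(\C)CC/C=C(\C)CCC=C(C)C)c1
F5 | step 6 | 3-[(2E,6E)-farnesyl]-4-methoxyphenol | COc1ccc(O)cc1C/C=C(\C)CC/C=C(\C)CCC=C(C)C
F6 | step 7 | 2-iodo-4,4-dimethoxy-5-[(2E,6E)-farnesyl]cyclohexa-2,5-dien-1-one | COC1(OC)C=C(I)C(=O)C=C1C/C=C(\C)CC/C=C(\C)CCC=C(C)C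
F7 | step 9 | racemic {6-hydroxy-3,3-dimethoxy-4-[(2E,6E)-farnesyl]cyclohexa-1,4-dien-1-yl}methyl acetate | CC(=O)OCC1=CC(OC)(OC)C(C/C=C(\C)CC/C=C(\C)CCC=C(C)C)=CC1O
F8 | step 9 | {(6R)-6-hydroxy-3,3-dimethoxy-4-[(2E,6E)-farnesyl]cyclohexa-1,4-dien-1-yl}methyl acetate | CC(=O)OCC1=CC(OC)(OC)C(C/C=C(\C)CC/C=C(\C)CCC=C(C)C)=C[C@H]1O
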